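**Retrosynthetic overview**

1. Target 29 ⇐ hydrolysis of the O5 enol lactone of 28 ⇐ C8–prenyl bond by catalyst-controlled dearomative prenylation of phenol 25, so that C8 is made quaternary last, from a planar carbon.
2. 25 ⇐ O1–C2 bond by cinchona-catalysed oxa-Michael closure of the pyranone (cis C2/C3) in o-tigloylphenol 23 ⇐ C4a–C4 bond by ortho-acylation of phenol-lactone 20.
3. Carbocycle C4a–C5–C6–C7–C8–C8a of 20 ⇐ two-carbon ring expansion of the four-membered ring of 15 (C8a, C6, C5, C4a) by insertion of siloxyalkyne 7 (C7–C8) into its C8a–C6 bond; 15 ⇐ 3-propylglutaric anhydride + ethoxyethyne; 7 ⇐ (R)-limonene oxide.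
4. Enabling feature: in the carbocycle, O sits on C5, C7, C8a and C on C4a, C6, C8 in strict alternation (cyclobutenone C=O + enol-ester O + ynol-ether O), and the CO2H of the C6 side chain is 1,5 to O5, so the two can be tied as a six-membered enol lactone fused to the cyclobutenone. This tether decides which oxygen emerges free (O8a), silylated (O7) or acylated (O5).
5. Ring order: cyclobutenone (step 6) → lactone (step 8) → carbocycle (step 9) → pyranone (step 11).

Key step: step 9

Remark (locants and abbreviations): ring atoms of all intermediates are called by the chroman-4-one locants of the target (O1, C2, C3, C4, C4a, C5, C6, C7, C8, C8a; C8 is the quaternary carbon). "C10 chain" = (2R)-5-methyl-2-(prop-1-en-2-yl)hex-5-en-1-yl; TIPS = triisopropylsilyl.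

Remark (assumptions): (+)-limonene oxide is the (4R) series and 3-propylglutaric anhydride is taken as commercial. The sense of induction of (DHQ)2AQN, quinine and the (R,R)-ligand is assigned by analogy; the pseudo-enantiomeric catalyst would be used wherever the sense proves opposite.

**Route**

Step 1
Reactants: 1 (4R)-limonene 1,2-oxide [(+)-limonene oxide, cis/trans mixture]
Product: 2 (3R)-6-oxo-3-(prop-1-en-2-yl)heptanal
Conditions: H5IO6, THF/H2O, 0 °C to rt
Reagents that add atoms: water, O
Why: Acid-promoted hydration of either epoxide diastereomer gives the trans-diol, which periodate cleaves (Malaprade glycol cleavage) to the same keto aldehyde, while the isopropenyl-bearing stereocentre, the future stereocentre of the C10 chain, is untouched.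

Step 2
Reactants: 2 (3R)-6-oxo-3-(prop-1-en-2-yl)heptanal
Product: 3 (5R)-8,8-dibromo-5-(prop-1-en-2-yl)oct-7-en-2-one
Conditions: CBr4, PPh3, CH2Cl2, 0 °C
Reagents that add atoms: tetrabromomethane, BrC(Br)(Br)Br
Why: Ramirez/Corey–Fuchs dibromo-olefination is much faster at the aldehyde than at the methyl ketone, so the carbon that will become C7 is attached to the future C8 without protecting the ketone.

Step 3
Reactants: 3 (5R)-8,8-dibromo-5-(prop-1-en-2-yl)oct-7-en-2-one
Product: 4 (4R)-1,1-dibromo-7-methyl-4-(prop-1-en-2-yl)octa-1,7-diene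
Conditions: Ph3PCH3Br, NaHMDS, THF, 0 °C to rt
Reagents that add atoms: methyltriphenylphosphonium bromide, C[P+](c1ccccc1)(c1ccccc1)c1ccccc1.[Br-]
Why: Wittig methylenation of the methyl ketone installs the terminal 2-methylallyl end of the C10 chain; the stereocentre is γ to the carbonyl and cannot epimerise, and any dehydrobromination to the bromoalkyne would converge in step 4.

Step 4
Reactants: 4 (4R)-1,1-dibromo-7-methyl-4-(prop-1-en-2-yl)octa-1,7-diene
Product: 7 triisopropyl{[(4R)-7-methyl-4-(prop-1-en-2-yl)oct-7-en-1-yn-1-yl]oxy}silane, via lithium acetylide 5 (not isolated), via lithium ynolate 6 (not isolated)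
Conditions: n-BuLi (2.1 equiv), THF, −78 to 0 °C; then t-BuOOLi (from t-BuOOH and LiHMDS), THF, −78 to 0 °C; then TIPSOTf, −78 °C
Reagents that add atoms: tert-butyl hydroperoxide, CC(C)(C)OO; triisopropylsilyl trifluoromethanesulfonate, CC(C)[Si](OS(=O)(=O)C(F)(F)F)(C(C)C)C(C)C
Why: Bromine–lithium exchange and Fritsch–Buttenberg–Wiechell rearrangement (second stage of the Corey–Fuchs sequence) give the lithium acetylide, which is oxygenated at carbon by lithium tert-butyl peroxide to the ynolate and O-silylated by the bulky silyl triflate, the established one-flask route from acetylides to 1-silyloxy-1-alkynes.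

Step 5
Reactants: 8 3-propylglutaric anhydride (4-propyloxane-2,6-dione)
Product: 9 (3R)-3-(2-methoxy-2-oxoethyl)hexanoic acid
Conditions: MeOH (10 equiv), (DHQ)2AQN (10 mol %), Et2O, −40 °C
Reagents that add atoms: methanol, CO
Why: Cinchona-alkaloid-catalysed desymmetrising methanolysis of the prochiral anhydride opens one enantiotopic carbonyl and sets the propyl-bearing stereocentre; in the (R)-hemiester the acid arm will become C6 and the ester arm the CH2CO2H of the target.

Step 6
Reactants: 9 (3R)-3-(2-methoxy-2-oxoethyl)hexanoic acid; 10 ethoxyethyne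
Product: 13 methyl (3S)-3-(2-ethoxy-4-oxocyclobut-2-en-1-yl)hexanoate (both epimers at the ring carbon), via acid chloride 11 (not isolated), via ketene 12 (not isolated)
Conditions: (COCl)2, cat. DMF, CH2Cl2, 0 °C to rt, evaporate; then 10 (3 equiv), Et3N (slow addition), Et2O, 0 °C to rt
Reagents that add atoms: none
Why: Dehydrochlorination of the acid chloride gives the monoalkylketene, which undergoes the known regioselective [2+2] cycloaddition with ethoxyethyne (ketene C=O carbon to the unsubstituted alkyne carbon) to the 3-ethoxy-4-alkylcyclobutenone; the new ring stereocentre is formed unselectively and is erased in step 7.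

Step 7
Reactants: 13 methyl (3S)-3-(2-ethoxy-4-oxocyclobut-2-en-1-yl)hexanoate
Product: 14 (3S)-3-(2-hydroxy-4-oxocyclobut-1-en-1-yl)hexanoic acid
Conditions: LiOH (4 equiv), THF/H2O, 0 °C to rt; then 2 M HCl to pH 1, rt
Reagents that add atoms: lithium hydroxide, [Li+].[OH-]; water, O
Why: Saponification of the methyl ester and hydrolysis of the vinylogous ester (addition–elimination, completed on acidification) give the symmetrical 2-alkylcyclobutane-1,3-dione as its enol, in which the former ring stereocentre is sp2, so both epimers of 13 converge.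

Step 8
Reactants: 14 (3S)-3-(2-hydroxy-4-oxocyclobut-1-en-1-yl)hexanoic acid
Product: 15 (5S)-5-propyl-2-oxabicyclo[4.2.0]oct-1(6)-ene-3,7-dione
Conditions: EDC·HCl (1.2 equiv), CH2Cl2, 0 °C to rt; short silica plug, used at once
Reagents that add atoms: none
Why: Carbodiimide activation closes the six-membered enol lactone by O-acylation of the vinylogous acid (the symmetry of the dione makes the choice of oxygen irrelevant), which ties O5 to the side-chain carboxyl and leaves the unsubstituted CH2 (C4a) as the only sp3 carbon of the four-membered ring.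

Step 9
Reactants: 15 (5S)-5-propyl-2-oxabicyclo[4.2.0]oct-1(6)-ene-3,7-dione; 7 triisopropyl{[(4R)-7-methyl-4-(prop-1-en-2-yl)oct-7-en-1-yn-1-yl]oxy}silane
Product: 20 (4S)-7-hydroxy-6-[(2R)-5-methyl-2-(prop-1-en-2-yl)hex-5-en-1-yl]-4-propyl-5-(triisopropylsilyloxy)-3,4-dihydro-2H-chromen-2-one (target locants: 8a-OH, 8-C10 chain, 7-OTIPS, O5/C6 lactone, 4a-H), via vinylketene 16 (not isolated), via spirocyclobutenone 17 (not isolated), via dienylketene 18 (not isolated), via cyclohexadienone 19 (not isolated)
Conditions: 7 (1.3 equiv), toluene, 100 °C, slow addition of 15; then 110 °C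
Reagents that add atoms: none
Why: Thermal 4π-electrocyclic opening of 15 can only break the C8a–C4a bond (C4a is the sole sp3 carbon of the four-membered ring) and gives vinylketene 16, whose ketene carbon C8a is attacked by the oxygen-free, nucleophilic carbon of ynol ether 7 in a regiospecific [2+2] cycloaddition (new bonds C8a–C8 and C6–C7) to spirocyclobutenone 17. A second 4π-opening (C8a–C6) gives dienylketene 18, and the six-membered carbocycle is closed by thermal disrotatory 6π-electrocyclisation between the ketene carbon and the exocyclic methylene (C8a–C4a), so that the ring of 20 is the four-membered ring of 15 with C8 and C7 inserted into its acyl–vinyl bond; tautomerisation of dienone 19 then gives the phenol. The closest known reaction is the Danheiser benzannulation of cyclobutenones with trialkylsilyloxyalkynes. No stereocentre is created; the propyl-bearing carbon of the lactone and the stereocentre of the C10 chain are not adjacent to any reacting centre and are carried through. What the step must deliver is the regiochemistry O8a–H / C8–chain / O7–Si / C6–C(sp3) / O5–acyl / C4a–H, and this is fixed by the polarisation of the ynol ether and by the enol-lactone tether of 15, which places the lactone oxygen on C5 and holds the two exocyclic π-bonds of 18 s-cis for ring closure. Ring-opened isomers of 17 with the wrong geometry cannot cyclise and revert to 17, so the cascade funnels into 20.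

Step 10
Reactants: 20 phenol-lactone (8a-OH, 4a-H); 21 (2E)-2-methylbut-2-enoyl chloride (tigloyl chloride)
Product: 23 (4S)-7-hydroxy-8-[(2E)-2-methylbut-2-enoyl]-6-[(2R)-5-methyl-2-(prop-1-en-2-yl)hex-5-en-1-yl]-4-propyl-5-(triisopropylsilyloxy)-3,4-dihydro-2H-chromen-2-one (target locants: tigloyl on C4a), via magnesium phenolate 22 (not isolated)
Conditions: EtMgBr (1.0 equiv), Et2O/toluene, 0 °C; then 21 (1.1 equiv), toluene, 0 °C to rt
Reagents that add atoms: none
Why: The bromomagnesium phenolate delivers the acid chloride through a six-membered chelate to the ortho carbon (magnesium-templated ortho-specific C-acylation of phenols), and C4a is the only unsubstituted ring position, so the tigloyl group enters between O8a and O5 without a Brønsted or strong Lewis acid that would attack the 1,1-disubstituted alkenes.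

Step 11
Reactants: 23 o-tigloylphenol
Product: 24 tricyclic chromanone-lactone: cis-(2R,3S)-2,3-dimethylchroman-4-one ring on O8a/C4a, (S)-CH(propyl)CH2C(=O) lactone bridging C6 and O5, 7-OTIPS, 8-C10 chain
Conditions: (−)-quinine (20 mol %), chlorobenzene, rt
Reagents that add atoms: none
Why: Cinchona-alkaloid-catalysed intramolecular oxa-Michael addition of an o-tigloylphenol: the quinine-bound phenol adds to one face of the enone to set C2 as R, and kinetic protonation of the enol gives the cis-(2R,3S) chromanone; only O8a can add because O5 is acylated and O7 silylated.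

Step 12
Reactants: 24 tricyclic chromanone-lactone (7-OTIPS)
Product: 25 7-hydroxy tricyclic chromanone-lactone (as 24 with free 7-OH)
Conditions: TBAF/AcOH (1:1, 1.5 equiv), THF, 0 °C
Reagents that add atoms: none
Why: Fluoride cleaves the aryl silyl ether and the acetic acid buffer protonates the phenoxide at once, so that the base-labile cis C3 centre and the aryl lactone are not exposed to free base.

Step 13
Reactants: 26 3-methylbut-2-en-1-ol (prenol)
Product: 27 tert-butyl 3-methylbut-2-en-1-yl carbonate
Conditions: Boc2O, Bu4NHSO4 (cat.), aq. NaOH, CH2Cl2, 0 °C to rt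
Reagents that add atoms: di-tert-butyl dicarbonate, CC(C)(C)OC(=O)OC(=O)OC(C)(C)C
Why: Phase-transfer acylation of the allylic alcohol gives the mixed carbonate that serves as a π-allyl precursor under neutral conditions.

Step 14
Reactants: 25 7-hydroxy tricyclic chromanone-lactone; 27 tert-butyl 3-methylbut-2-en-1-yl carbonate
Product: 28 dienone-lactone: (8R)-8-prenyl-8-(C10 chain) 7-oxo compound with C6=C5 and C4a=C8a double bonds, the O5/C6 lactone and the cis-(2R,3S)-pyranone (the O5-lactone of 29)
Conditions: Pd2(dba)3·CHCl3 (2.5 mol %), (R,R)-DACH-phenyl ligand [N,N′-(1R,2R)-cyclohexane-1,2-diylbis(2-diphenylphosphinobenzamide)] (7.5 mol %), 27 (1.3 equiv), toluene, 0 °C to rt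
Reagents that add atoms: none
Why: Proposed new method: ionisation of 27 by Pd(0)–L* gives a cationic η3-prenyl complex and tert-butoxide, which deprotonates the acidic 7-OH; the phenoxide, whose C4a is acylated and whose C6 is locked in the lactone ring, can only be C-alkylated at C8, at the unsubstituted prenyl terminus, while O-prenylation is reversible under Pd(0); the chiral pocket is to select the face of C8 anti to the 2- and 3-methyl and the propyl groups, which is also the less hindered face (matched case), setting C8 as R; the closest known reactions are the Pd-catalysed asymmetric allylic dearomatisation of 1-substituted 2-naphthols and the non-asymmetric Pd-catalysed dearomative allylation of acylphloroglucinols.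

Step 15
Reactants: 28 dienone-lactone
Product: 29 (3S)-3-[(2R,3S,8R)-5-hydroxy-2,3-dimethyl-8-(3-methylbut-2-en-1-yl)-8-[(2R)-5-methyl-2-(prop-1-en-2-yl)hex-5-en-1-yl]-4,7-dioxo-3,4,7,8-tetrahydro-2H-chromen-6-yl]hexanoic acid (target, CNP0294320.1)
Conditions: NaHCO3, THF/H2O, rt; then 1 M HCl to pH 3
Reagents that add atoms: water, O
Why: The lactone is now the enol ester of a vinylogous acid (O5 on the C5=C6–C7=O unit) and is hydrolysed by bicarbonate water far below the pH at which the cis-chromanone epimerises, releasing the C5 enol and the carboxylic acid together without touching a stereocentre.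

**Compound list**

1 | (4R)-limonene 1,2-oxide (cis/trans mixture) | CC(=C)[C@@H]1CCC2(C)OC2C1 | starting material
2 | (3R)-6-oxo-3-(prop-1-en-2-yl)heptanal | O=CC[C@@H](CCC(C)=O)C(C)=C | intermediate
3 | (5R)-8,8-dibromo-5-(prop-1-en-2-yl)oct-7-en-2-one | BrC(Br)=CC[C@@H](CCC(C)=O)C(C)=C | intermediate
4 | (4R)-1,1-dibromo-7-methyl-4-(prop-1-en-2-yl)octa-1,7-diene | BrC(Br)=CC[C@@H](CCC(C)=C)C(C)=C | intermediate
5 | lithium (4R)-7-methyl-4-(prop-1-en-2-yl)oct-7-en-1-yn-1-ide | [Li]C#CC[C@@H](CCC(C)=C)C(C)=C | intermediate
6 | lithium (4R)-7-methyl-4-(prop-1-en-2-yl)oct-7-en-1-yn-1-olate | [Li]OC#CC[C@@H](CCC(C)=C)C(C)=C | intermediate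
7 | triisopropyl{[(4R)-7-methyl-4-(prop-1-en-2-yl)oct-7-en-1-yn-1-yl]oxy}silane | CC(C)[Si](OC#CC[C@@H](CCC(C)=C)C(C)=C)(C(C)C)C(C)C | intermediate
8 | 3-propylglutaric anhydride (4-propyloxane-2,6-dione) | CCCC1CC(=O)OC(=O)C1 | starting material
9 | (3R)-3-(2-methoxy-2-oxoethyl)hexanoic acid | CCC[C@@H](CC(=O)OC)CC(=O)O | intermediate
10 | ethoxyethyne | CCOC#C | starting material
11 | methyl (3S)-3-(2-chloro-2-oxoethyl)hexanoate | CCC[C@@H](CC(=O)OC)CC(Cl)=O | intermediate
12 | methyl (3S)-3-(2-oxoethenyl)hexanoate (ketene) | CCC[C@@H](CC(=O)OC)C=C=O | intermediate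
13 | methyl (3S)-3-(2-ethoxy-4-oxocyclobut-2-en-1-yl)hexanoate (ring carbon: both epimers) | CCC[C@@H](CC(=O)OC)C1C(=O)C=C1OCC | intermediate
14 | (3S)-3-(2-hydroxy-4-oxocyclobut-1-en-1-yl)hexanoic acid | CCC[C@@H](CC(=O)O)C1=C(O)CC1=O | intermediate
15 | (5S)-5-propyl-2-oxabicyclo[4.2.0]oct-1(6)-ene-3,7-dione | O=C1CC2=C1[C@@H](CCC)CC(=O)O2 | intermediate
16 | (4S)-6-methylidene-5-(oxomethylidene)-4-propyloxan-2-one (vinylketene) | O=C=C1[C@@H](CCC)CC(=O)OC1=C | intermediate
17 | spirocyclobutenone: ring C8a(=O)–C8(C10 chain)=C7(OTIPS)–C6, spiro at C6 to the (4S)-6-methylidene-4-propyloxan-2-one ring (spiro carbon: both epimers) | O=C1C(C[C@@H](CCC(C)=C)C(C)=C)=C(O[Si](C(C)C)(C(C)C)C(C)C)C12[C@@H](CCC)CC(=O)OC2=C | intermediate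
18 | dienylketene: O=C8a=C8(C10 chain)–C7(OTIPS)=C6, C6 being C5 of (4S)-6-methylidene-4-propyloxan-2-one; ketene carbon cis to the methylidene-bearing carbon | O=C=C(C[C@@H](CCC(C)=C)C(C)=C)/C(O[Si](C(C)C)(C(C)C)C(C)C)=C1\C(=C)OC(=O)C[C@@H]1CCC | intermediate
19 | cyclohexa-2,4-dienone tautomer of 20 (C8a=O, C4a H2) | O=C1CC2=C(C(O[Si](C(C)C)(C(C)C)C(C)C)=C1C[C@@H](CCC(C)=C)C(C)=C)[C@@H](CCC)CC(=O)O2 | intermediate
20 | (4S)-7-hydroxy-6-[(2R)-5-methyl-2-(prop-1-en-2-yl)hex-5-en-1-yl]-4-propyl-5-(triisopropylsilyloxy)-3,4-dihydro-2H-chromen-2-one | Oc1cc2OC(=O)C[C@H](CCC)c2c(O[Si](C(C)C)(C(C)C)C(C)C)c1C[C@@H](CCC(C)=C)C(C)=C | intermediate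
21 | (2E)-2-methylbut-2-enoyl chloride (tigloyl chloride) | C/C=C(\C)C(Cl)=O | starting material
22 | bromomagnesium phenolate of 20 | Br[Mg]Oc1cc2OC(=O)C[C@H](CCC)c2c(O[Si](C(C)C)(C(C)C)C(C)C)c1C[C@@H](CCC(C)=C)C(C)=C | intermediate
23 | (4S)-7-hydroxy-8-[(2E)-2-methylbut-2-enoyl]-6-[(2R)-5-methyl-2-(prop-1-en-2-yl)hex-5-en-1-yl]-4-propyl-5-(triisopropylsilyloxy)-3,4-dihydro-2H-chromen-2-one | C/C=C(\C)C(=O)c1c(O)c(C[C@@H](CCC(C)=C)C(C)=C)c(O[Si](C(C)C)(C(C)C)C(C)C)c2c1OC(=O)C[C@@H]2CCC | intermediate
24 | tricyclic chromanone-lactone: cis-(2R,3S)-2,3-dimethylchroman-4-one, O5/C6 bridged by the (S)-CH(propyl)CH2C(=O) lactone, 7-OTIPS, 8-C10 chain | CCC[C@H]1CC(=O)Oc2c1c(O[Si](C(C)C)(C(C)C)C(C)C)c(C[C@@H](CCC(C)=C)C(C)=C)c1O[C@H](C)[C@H](C)C(=O)c12 | intermediate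
25 | 7-hydroxy tricyclic chromanone-lactone (24 with free 7-OH) | CCC[C@H]1CC(=O)Oc2c1c(O)c(C[C@@H](CCC(C)=C)C(C)=C)c1O[C@H](C)[C@H](C)C(=O)c12 | intermediate
26 | 3-methylbut-2-en-1-ol (prenol) | CC(C)=CCO | starting material
27 | tert-butyl 3-methylbut-2-en-1-yl carbonate | CC(C)=CCOC(=O)OC(C)(C)C | intermediate
28 | dienone-lactone: (8R)-8-prenyl-8-(C10 chain)-7-oxo compound, O5/C6 lactone, cis-(2R,3S)-pyranone (O5-lactone of 29) | C=C(C)CC[C@H](C[C@@]1(CC=C(C)C)C(=O)C3=C(OC(=O)C[C@@H]3CCC)C2=C1O[C@H](C)[C@H](C)C2=O)C(=C)C | intermediate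
29 | (3S)-3-[(2R,3S,8R)-5-hydroxy-2,3-dimethyl-8-(3-methylbut-2-en-1-yl)-8-[(2R)-5-methyl-2-(prop-1-en-2-yl)hex-5-en-1-yl]-4,7-dioxo-3,4,7,8-tetrahydro-2H-chromen-6-yl]hexanoic acid | C=C(C)CC[C@H](C[C@@]1(CC=C(C)C)C(=O)C([C@@H](CCC)CC(=O)O)=C(O)C2=C1O[C@H](C)[C@H](C)C2=O)C(=C)C | target

**Summary and risks**

Total step count: 15. Longest linear sequence: 10 steps (8 → 29 through steps 5–12, 14 and 15; the branch from 1 through steps 1–4 is equally long).

Steps most likely to fail:

1. Step 14 (Proposed new method). The chiral π-prenyl-palladium complex may discriminate the two faces of C8 poorly, the phenoxide may be O-prenylated faster than the ether is re-ionised, or the lactone may shift from O5 to O7 through the free phenoxide before alkylation. The shift is not destructive: the O7-lactone isomer would be alkylated para to the 5-phenoxide at the same carbon and would give the same acid in step 15. Fallback (known chemistry, substrate control in place of catalyst control): starting from 25, the sodium phenoxide (NaH, toluene) would be C-alkylated with prenyl bromide under the heterogeneous non-polar conditions used for gem-dialkylation of acylphloroglucinols, relying on the intrinsic preference for attack anti to the propyl and methyl groups. This should give 28 together with the C8 epimer of 28 F1; the two would be separated by preparative chromatography, and the route is rejoined at 28.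

2. Step 9 (key step). The vinylketene may be intercepted by the phenolic OH of the product (aryl ester formation), the vinylogous anhydride 15 may transfer its acyl group, or the siloxyalkyne may isomerise to a silylketene on long heating. Fallback (silyl enol ether in place of the enol lactone, lactone closed after the annulation): starting from 13, dilute HCl in THF would hydrolyse only the vinylogous ester to methyl (3S)-3-(2-hydroxy-4-oxocyclobut-1-en-1-yl)hexanoate F2. TBSCl and Et3N would give methyl (3S)-3-[2-(tert-butyldimethylsilyloxy)-4-oxocyclobut-1-en-1-yl]hexanoate F3, which has the same CH2 as its only sp3 ring carbon. The same thermal annulation with 7 would give the phenol methyl (3S)-3-{6-(tert-butyldimethylsilyloxy)-4-hydroxy-3-[(2R)-5-methyl-2-(prop-1-en-2-yl)hex-5-en-1-yl]-2-(triisopropylsilyloxy)phenyl}hexanoate F4. KHF2 in MeOH would cleave the less hindered aryl TBS ether, and the freed 5-OH would lactonise onto the methyl ester with PPTS in warm toluene, returning to the route at 20.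

3. Step 10. The magnesium phenolate may be acylated at oxygen instead of at C4a, or 23 may close to the chromanone without the catalyst and so without control of C2/C3. Fallback (cross-coupling in place of electrophilic acylation): starting from 20, N-iodosuccinimide would iodinate the single free ring position to give the C4a-iodo derivative of 20 F5. A carbonylative Stille coupling (CO, Pd(0), tributyl[(2E)-but-2-en-2-yl]stannane) under neutral conditions would then deliver 23, where the route is rejoined.

Further compounds
F1 | step 14 | C8 epimer of 28 [(8S)-dienone-lactone] | C=C(C)CC[C@H](C[C@]1(CC=C(C)C)C(=O)C3=C(OC(=O)C[C@@H]3CCC)C2=C1O[C@H](C)[C@H](C)C2=O)C(=C)C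
F2 | step 9 | methyl (3S)-3-(2-hydroxy-4-oxocyclobut-1-en-1-yl)hexanoate | CCC[C@@H](CC(=O)OC)C1=C(O)CC1=O
F3 | step 9 | methyl (3S)-3-[2-(tert-butyldimethylsilyloxy)-4-oxocyclobut-1-en-1-yl]hexanoate | CCC[C@@H](CC(=O)OC)C1=C(O[Si](C)(C)C(C)(C)C)CC1=O
F4 | step 9 | methyl (3S)-3-{6-(tert-butyldimethylsilyloxy)-4-hydroxy-3-[(2R)-5-methyl-2-(prop-1-en-2-yl)hex-5-en-1-yl]-2-(triisopropylsilyloxy)phenyl}hexanoate | COC(=O)C[C@H](CCC)c1c(O[Si](C)(C)C(C)(C)C)cc(O)c(C[C@@H](CCC(C)=C)C(C)=C)c1O[Si](C(C)C)(C(C)C)C(C)C
F5 | step 10 | (4S)-7-hydroxy-8-iodo-6-[(2R)-5-methyl-2-(prop-1-en-2-yl)hex-5-en-1-yl]-4-propyl-5-(triisopropylsilyloxy)-3,4-dihydro-2H-chromen-2-one | Oc1c(I)c2OC(=O)C[C@H](CCC)c2c(O[Si](C(C)C)(C(C)C)C(C)C)c1C[C@@H](CCC(C)=C)C(C)=C
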